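## Numbering used throughout

Ring atoms carry germacrane numbers in every intermediate, including the tricyclic ones. C1=C10 is the ring olefin (methyl C14 on C10), C3 bears the angelate, C4 (methyl C15) and C5 are the epoxide carbons, C6 bears the acetate and C7 the isopropyl group.

Compounds: 1 ethyl 1-bromocyclobutane-1-carboxylate; 2 cyclobut-1-ene-1-carboxylic acid; 3 methyl cyclobut-1-ene-1-carboxylate; 4 (S)-piperitone; 5 tricyclic keto ester (photoadduct); 6 tricyclic diol; 7 hydroxy tosylate; 8 silylated tosylate; 9 silyl ether with C15 as methyl; 10 tricyclic carbinol with C15 as methyl; 11 tricyclic ketone; 12 (4Z)-dienone; 13 C4 selenide; 14 selenoxide; 15 (4E)-dienone; 16 silyl dienol ether; 17 3-hydroxy dienone; 18 epoxy hydroxy ketone; 19 angelic acid; 20 mixed anhydride; 21 epoxy keto angelate; 22 epoxy hydroxy angelate; 23 target.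

## Analysis of the target

The target is a germacrane: one ten-membered carbocycle with an E trisubstituted olefin at C1=C10, a trans trisubstituted epoxide at C4–C5, an angelate on C3, an acetate on C6 and an isopropyl group on C7. Its five stereocentres C3 to C7 are contiguous (3S,4R,5R,6R,7S). The epoxide is the one a 4E olefin gives; its oxygen is syn (threo) to the C3 oxygen and anti (erythro) to the C6 oxygen, and the C6 acetate is cis to the C7 isopropyl group on the ring. The sensitive groups are the angelate (isomerised to the tiglate by nucleophiles, acid or heat) and the epoxide, which is flanked by two acyloxy carbons and faces a transannular olefin. In precursors, an E,E-1(10),4-diene is prone to Cope rearrangement and acid-induced transannular cyclisation, and a C6 ketone makes C7 an epimerisable α-centre. The hard parts are the medium ring with its E olefin, telling C1=C10 and C4=C5 apart, and carrying stereochemical information from C7 through a flexible ring to C3, C4, C5 and C6. The strategy rests on the 1,5-relationship of C1=C10 and C4/C5: the ring is a masked cyclodeca-1(10),4-diene, the cycloreversion product of a cyclobutane built from C1, C4, C5 and C10, in which C5–C10 with its C6 oxygen, C7 isopropyl and C10 methyl is (S)-piperitone 4 and C1–C4 with C15 is the cyclobutene ester 3. In the crossed ring conformer that the C7 isopropyl group should select, the C3 oxygen, the epoxide oxygen and the C6 hydrogen all lie on the outer face, so each can in principle be delivered by peripheral attack.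

## Retrosynthetic reasoning

**23 to 21.** The C6 acetate is removed first, giving alcohol 22, and the C6–H bond is then cut to reach ketone 21. Placing the ketone next to the finished epoxide lets the epoxide oxygen steer the hydride by chelation to the erythro alcohol the target needs. An allylic C6 alcohol on the diene would instead direct epoxidation to the threo series through A(1,3) strain with C15.

**21 to 18 and 19.** The angelate C–O acyl bond is cut to alcohol 18 and angelic acid 19. Acylating before the ketone is reduced means the C3 and C6 hydroxyls never coexist, so no protecting group is needed at this stage.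

**18 to 17.** The two epoxide C–O bonds are cut to the E enone 17. Only at the enone stage is C4=C5 electronically distinct from C1=C10, so a nucleophilic oxidant touches it alone. The forward step must add oxygen to the outer face, syn to the C3 hydroxyl.

**17 to 15.** The C3–O bond is cut. C3 is the γ-position of enone 15, the only handle that distinguishes it from the allylic positions of C1=C10. A base-generated dienolate is excluded, because C7 is the sole stereocentre of 15 and is α to the ketone. The silyl dienol ether 16 is therefore made by soft enolisation, where loss of the C7 proton would give a constitutional isomer and not the C7 epimer.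

**15 to 12.** The geometry of C4=C5 is changed. A thermodynamic equilibration cannot be relied on, since in a ten-membered ring the ring-cis enone is normally the more stable isomer. The inversion is therefore done under kinetic control by addition and syn-elimination through 13 and 14.

**12 to 11.** C5–C10 and C1–C4 are reconnected. This turns both ring olefins into the central cyclobutane of tricycle 11 and replaces medium-ring formation by a strain-driven fragmentation. The forward thermolysis must be brief and base-free.

**11 to 5.** The C15 methyl is traced to the ester of 5 through 6, 8 and 10. The ester is needed only to steer the cycloaddition, and it is reduced while the skeleton is rigid and contains no 1,5-diene. Because the C6 oxygen sits cis to C15 across the C4–C5 bond of the cyclobutane, it is silylated for the hydride displacement so that it cannot close a cyclic ether onto C15.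

**5 to 4 and 3.** C5–C4 and C10–C1 are cut, the key disconnection. It returns a chiral-pool enone carrying C6 oxygen, C7 and C14, and a four-carbon partner carrying C15. The forward step needs head-to-head regiochemistry only.

**3 to 1.** The cyclobutene ester comes from acid 2 by O-methylation, and 2 from bromo ester 1 by dehydrobromination.

## Alternatives that were turned down

**Alternative 1: Ireland–Claisen ring contraction.**
- Disconnection: the C7–C8 ring bond, traced to a fourteen-membered allylic lactone.
- Forward key step: LiN(iPr)2 and Me3SiCl form the silyl ketene acetal, whose [3,3] shift contracts the ring to acid A1.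
- For: the ring forms at low temperature, and chirality is transferred to C7 through an ordered transition state. Both ring olefins and the C3 and C6 oxygens are in place beforehand, with configurations set in open-chain chemistry. On C3 and on olefin geometry this is stronger than the chosen route, which needs a late γ-oxygenation and a geometry inversion.
- Against: A1 carries a C8 carboxyl the target lacks and an isopropenyl group that must be saturated beside two trisubstituted ring olefins. The macrolactone needs a long linear sequence and a macrolactonisation. The final epoxidation would face an E,E-diene with an allylic C6 oxygen, where both site and face are unfavourable.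
- Comparison: the chosen route offers ring assembly from two small pieces in two operations, C7 from the chiral pool, and no surplus carbon.

**Alternative 2: anionic oxy-Cope ring expansion.**
- Disconnection: C8–C9 is cut and C1–C6 reconnected, giving a six-membered tertiary carbinol with two alkenyl arms.
- Forward key step: KH with 18-crown-6 generates the alkoxide, and the [3,3] shift gives ketone A2.
- For: the ring expansion runs at or below room temperature, which is at least as safe for the diene as a 190 °C thermolysis. The C3 oxygen is present from the outset with fixed configuration, so on C3 it is stronger than the chosen route.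
- Against: C7 is created by protonation of a ten-membered enolate and is not controlled by anything reliable. The carbinol needs a diastereoselective 1,2-addition. A2 is again the 4Z enone, so the geometry inversion remains.
- Comparison: the chosen route offers a C7 that is never formed on the ring but brought in with 4, and it pays with the later C3 oxygenation.

**Alternative 3: B-alkyl Suzuki macrocyclisation.**
- Disconnection: the C9–C10 bond, traced to an open chain with a terminal vinyl group and a C10 alkenyl iodide.
- Forward key step: hydroboration with 9-borabicyclo[3.3.1]nonane, then coupling with PdCl2(dppf) and Cs2CO3 (the cycle runs on zerovalent palladium) closes the ring to A3.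
- For: C3, C6, C7 and both olefin geometries are set by acyclic stereocontrol before the ring exists. This is the strongest of the four strategies in stereochemical security.
- Against: closing a strained ten-membered E,E-diene by cross-coupling competes with oligomerisation, β-hydride elimination and protodeboronation, and needs high dilution. The precursor is long. The endgame must epoxidise C4=C5, deactivated by two allylic C–O bonds, in the presence of the more electron-rich C1=C10, and the C6 acetate biases the face the wrong way.
- Comparison: the chosen route offers ring formation driven by strain release and an epoxidation made chemoselective by polarity at the enone stage.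

Key step: step 3

Assumption: (S)-(+)-piperitone of high enantiomeric purity is taken as purchasable and is kept away from base, because its stereocentre becomes C7.

## Route

Step 1
Reactants: 1 ethyl 1-bromocyclobutane-1-carboxylate
Product: 2 cyclobut-1-ene-1-carboxylic acid
Conditions: KOH (powdered, excess), toluene, reflux; then aq. HCl, 0 °C
Reagents that add atoms: potassium hydroxide, [K+].[OH-]
Why: E2 dehydrobromination of the tertiary α-bromo ester with concurrent saponification is the established entry to this acid; the carboxylate salt resists conjugate addition and polymerisation, which the free ester would not under alkoxide conditions.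

Step 2
Reactants: 2 cyclobut-1-ene-1-carboxylic acid
Product: 3 methyl cyclobut-1-ene-1-carboxylate
Conditions: MeI, K2CO3, DMF, 0 → 20 °C; distilled and used fresh
Reagents that add atoms: iodomethane, CI
Why: SN2 O-alkylation of the carboxylate avoids the acidic conditions under which the strained acrylate-type ester oligomerises.

Step 3
Reactants: 4 (S)-piperitone; 3 methyl cyclobut-1-ene-1-carboxylate
Product: 5 methyl 1-methyl-7-oxo-8-(propan-2-yl)tricyclo[4.4.0.0(2,5)]decane-5-carboxylate (cis-anti-cis head-to-head adduct; one of the two facial series is drawn)
Conditions: hν (medium-pressure Hg lamp, Pyrex, λ > 300 nm), CH2Cl2, degassed, −20 °C; cyclobutene ester in excess, surplus recovered by distillation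
Reagents that add atoms: none
Why: Excitation of the enone and intersystem crossing give the twisted triplet of 4, which adds to the strained acceptor-substituted double bond of 3: C10 (the enone β-carbon) bonds first to the unsubstituted cyclobutene carbon C1, and the resulting triplet 1,4-diradical, stabilised at C5 by the ketone and at C4 by the ester, closes C5–C4 after spin inversion. This is the enone–alkene [2+2] photocycloaddition in its enone–cyclobutene form. One ring is closed, the central cyclobutane C5–C4–C1–C10, by recombination of the 1,4-diradical (four-membered ring closure), while the six- and four-membered rings of the partners are kept. The selectivity the route needs is head-to-head regiochemistry, secured by the ester (the more stable diradical has the radical α to the ester) and by sterics (the quaternary C10 is formed with the CH terminus). Of the four new stereocentres, C1 and C4 are cis because they come from a cis ring olefin, C5 and C10 close to the less strained cis-fused bicyclo[4.2.0]octanone, and the cyclobutene approaches with its CH2–CH2 bridge turned away from the six-membered ring (anti). Which enone face is used relative to C7 is not controlled and need not be, since C1, C4, C5 and C10 all become trigonal in step 8. C7 lies outside the chromophore and keeps the configuration of 4. Any trans-fused adduct is separated and not epimerised with base, so that C7–H is never exposed.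

Step 4
Reactants: 5 tricyclic keto ester
Product: 6 5-(hydroxymethyl)-1-methyl-8-(propan-2-yl)tricyclo[4.4.0.0(2,5)]decan-7-ol (both C6 carbinol epimers)
Conditions: LiAlH4, THF, 0 °C
Reagents that add atoms: none
Why: Hydride reduction of ester and ketone; carbonyl addition at 0 °C is far faster than enolisation, any lactone formed in passing from the cis C6 alkoxide is reduced on to the same diol, and the carbinol configuration is irrelevant because C6 is re-oxidised in step 7.

Step 5
Reactants: 6 tricyclic diol
Product: 8 [1-methyl-8-(propan-2-yl)-7-(triethylsilyloxy)tricyclo[4.4.0.0(2,5)]decan-5-yl]methyl 4-methylbenzenesulfonate (both C6 epimers), via hydroxy tosylate 7 (not isolated)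
Conditions: TsCl (1.1 equiv), pyridine, CH2Cl2, 0 °C; then Et3SiOTf (1.5 equiv), −20 → 0 °C, same flask
Reagents that add atoms: 4-methylbenzenesulfonyl chloride, Cc1ccc(cc1)S(Cl)(=O)=O; triethylsilyl trifluoromethanesulfonate, CC[Si](CC)(CC)OS(=O)(=O)C(F)(F)F
Why: Selective sulfonylation of the primary hydroxyl (the secondary C6 hydroxyl, flanked by the ring fusion and the isopropyl-bearing carbon, reacts much more slowly) is followed by O-silylation of C6 with the silyl triflate. The C6 oxygen sits cis to C15 across the C4–C5 cyclobutane bond and would close an oxolane onto the tosylate once it met base, so it is capped in the same flask before any basic reagent is applied.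

Step 6
Reactants: 8 silylated tosylate
Product: 10 1,5-dimethyl-8-(propan-2-yl)tricyclo[4.4.0.0(2,5)]decan-7-ol (both C6 epimers), via silyl ether 9 (not isolated)
Conditions: LiEt3BH (3 equiv), THF, 65 °C; then 1 M aq. HCl–THF, 20 °C
Reagents that add atoms: none
Why: SN2 hydride displacement of a neopentyl-type tosylate, for which the triethylborohydride is the reagent of choice; the exocyclic carbon on a cyclobutane is less shielded than an open-chain neopentyl centre, and the silyl ether keeps the C6 oxygen from competing as an internal nucleophile. Mild acid hydrolysis of the triethylsilyl ether then frees the carbinol.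

Step 7
Reactants: 10 tricyclic carbinol
Product: 11 1,5-dimethyl-8-(propan-2-yl)tricyclo[4.4.0.0(2,5)]decan-7-one (cis-anti-cis)
Conditions: Dess–Martin periodinane, NaHCO3, CH2Cl2, 0 → 20 °C
Reagents that add atoms: none
Why: Buffered, non-enolising oxidation returns the C6 ketone and merges the carbinol epimers without touching C7.

Step 8
Reactants: 11 tricyclic ketone
Product: 12 (1(10)E,4Z,7S)-germacra-1(10),4-dien-6-one
Conditions: toluene (0.02 M, degassed), sealed base-washed silylated glass, 190 °C, about 1 h, stopped at partial conversion; recovered ketone recycled
Reagents that add atoms: none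
Why: Thermal cleavage of the bicyclo[2.2.0]hexane unit: homolysis of the shared C1–C4 bond gives a cyclohexane-1,4-diyl that fragments across C5–C10, a known route from such photoadducts to cyclodeca-1,5-dienes. The formal σ2s+σ2a course gives one ring-cis and one ring-trans olefin from a cis-anti-cis precursor, expected as 1(10)E,4Z because the conjugating C4=C5 bond can form in the less strained cis geometry; this E,Z isomer resists the Cope rearrangement that would consume an E,E isomer at this temperature. Both facial series of 11 converge here, and neutral glass keeps C7 intact.

Step 9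
Reactants: 12 (4Z)-dienone
Product: 15 (1(10)E,4E,7S)-germacra-1(10),4-dien-6-one, via selenide 13 (not isolated), via selenoxide 14 (not isolated)
Conditions: PhSeH (1.3 equiv), Et3N (0.1 equiv), CH2Cl2, 0 → 20 °C; then NaIO4, NaHCO3, MeOH–H2O, 0 → 20 °C
Reagents that add atoms: none
Why: Conjugate addition of the weakly basic selenol (pKa about 6) to C4 removes the C4=C5 bond without enolising toward C7. The selenoxide then undergoes stereospecific syn-elimination toward the acidified C5–H; in a ten-membered ring the syn-periplanar H–C5–C4–Se array is reached with C3 and C6 anti, so the ring-trans 4E enone should be the kinetic product, as in syn-eliminations of cyclodecyl amine oxides. Periodate leaves C1=C10 alone, and the Cope-labile E,E-dienone never meets heat or an equilibrating nucleophile.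

Step 10
Reactants: 15 (4E)-dienone
Product: 17 (1(10)E,3S,4E,7S)-3-hydroxygermacra-1(10),4-dien-6-one, via silyl dienol ether 16 (not isolated)
Conditions: Me3SiOTf (1.2 equiv), Et3N (2 equiv), CH2Cl2, −78 °C; pentane extraction; then dimethyldioxirane (1.0 equiv), acetone–CH2Cl2, −78 → −40 °C; pH 7 buffer–THF, 0 °C
Reagents that add atoms: dimethyldioxirane, CC1(C)OO1
Why: Soft enolisation: O-silylation puts positive charge on C4, and proton loss from the ring methylene C3 (the more substituted, endocyclic diene) is expected to outrun loss from the hindered tertiary C7–H; a C7 deprotonation would give a constitutional isomer and not the C7 epimer, so the configurational purity of 17 is not at stake. The neutral dioxirane attacks the terminal C3=C4 bond of the electron-rich dienol ether in preference to the isolated C1=C10 (γ-attack, as in the 6-hydroxylation of steroidal 3,5-dienol ethers), and collapse of the epoxide restores the enone from the s-trans diene, which should return the 4E geometry. Oxygen enters on the outer face of the crossed ring conformer selected by the C7 isopropyl group, which corresponds to 3S.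

Step 11
Reactants: 17 3-hydroxy dienone
Product: 18 (1(10)E,3S,4R,5S,7S)-4,5-epoxy-3-hydroxygermacr-1(10)-en-6-one
Conditions: tBuOOH (3 equiv), KH (1.5 equiv), THF, −20 °C
Reagents that add atoms: tert-butyl hydroperoxide, CC(C)(C)OO
Why: Weitz–Scheffer epoxidation: the peroxide anion adds only to the enone β-carbon C4 (C1=C10 is inert to nucleophilic oxidants), and closure from the ring-trans enolate gives the trans epoxide. Attack on the outer face, on the side of the C3 hydroxyl that can hold the potassium peroxide, gives the threo 3,4-relationship. The peroxide anion, kept in the presence of excess hydroperoxide, is too weak a base to enolise toward C7 at −20 °C.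

Step 12
Reactants: 18 epoxy hydroxy ketone; 19 angelic acid
Product: 21 (1(10)E,3S,4R,5S,7S)-4,5-epoxy-6-oxogermacr-1(10)-en-3-yl (Z)-2-methylbut-2-enoate, via mixed anhydride 20 (not isolated)
Conditions: angelic acid, 2,4,6-Cl3C6H2COCl, Et3N, toluene, 20 °C; then the epoxy alcohol, toluene, 70 °C
Reagents that add atoms: none
Why: Yamaguchi-type acyl transfer from the mixed anhydride without a nucleophilic pyridine catalyst, the conditions known to give angelates without Z to E isomerisation to tiglates. The C3 hydroxyl is the only one present, and the 1,5-diene is gone, so moderate heating is safe.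

Step 13
Reactants: 21 epoxy keto angelate
Product: 22 (1(10)E,3S,4R,5R,6R,7S)-4,5-epoxy-6-hydroxygermacr-1(10)-en-3-yl (Z)-2-methylbut-2-enoate
Conditions: Zn(BH4)2, Et2O, −20 → 0 °C
Reagents that add atoms: none
Why: Chelation-controlled reduction of an α,β-epoxy ketone: zinc bridges the ketone and epoxide oxygens and hydride enters from the outer face, anti to C4, which gives the erythro (6R) alcohol. The conjugated ester, the epoxide and the olefin are not reduced at this temperature.

Step 14
Reactants: 22 epoxy hydroxy angelate
Product: 23 (1(10)E,3S,4R,5R,6R,7S)-6-acetoxy-4,5-epoxygermacr-1(10)-en-3-yl (Z)-2-methylbut-2-enoate (target)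
Conditions: Ac2O, pyridine, DMAP (0.1 equiv), CH2Cl2, 0 → 20 °C
Reagents that add atoms: acetic anhydride, CC(=O)OC(C)=O
Why: Standard acylation of the remaining hindered secondary alcohol; the formed angelate and the epoxide tolerate these mild basic conditions.

## Compound list

1 | ethyl 1-bromocyclobutane-1-carboxylate | CCOC(=O)C1(Br)CCC1 | starting material
2 | cyclobut-1-ene-1-carboxylic acid | OC(=O)C1=CCC1 | intermediate
3 | methyl cyclobut-1-ene-1-carboxylate | COC(=O)C1=CCC1 | intermediate
4 | (S)-piperitone, (6S)-3-methyl-6-(propan-2-yl)cyclohex-2-en-1-one | CC1=CC(=O)[C@H](C(C)C)CC1 | starting material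
5 | methyl 1-methyl-7-oxo-8-(propan-2-yl)tricyclo[4.4.0.0(2,5)]decane-5-carboxylate, cis-anti-cis head-to-head adduct, isopropyl centre as in 4, one facial series drawn | C[C@]12CC[C@@H](C(C)C)C(=O)[C@H]1[C@]1(C(=O)OC)CC[C@@H]12 | intermediate
6 | 5-(hydroxymethyl)-1-methyl-8-(propan-2-yl)tricyclo[4.4.0.0(2,5)]decan-7-ol, both carbinol epimers | C[C@]12CC[C@@H](C(C)C)C(O)[C@H]1[C@]1(CO)CC[C@@H]12 | intermediate
7 | [7-hydroxy-1-methyl-8-(propan-2-yl)tricyclo[4.4.0.0(2,5)]decan-5-yl]methyl 4-methylbenzenesulfonate, both carbinol epimers | C[C@]12CC[C@@H](C(C)C)C(O)[C@H]1[C@]1(COS(=O)(=O)c3ccc(C)cc3)CC[C@@H]12 | intermediate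
8 | [1-methyl-8-(propan-2-yl)-7-(triethylsilyloxy)tricyclo[4.4.0.0(2,5)]decan-5-yl]methyl 4-methylbenzenesulfonate, both C6 epimers | C[C@]12CC[C@@H](C(C)C)C(O[Si](CC)(CC)CC)[C@H]1[C@]1(COS(=O)(=O)c3ccc(C)cc3)CC[C@@H]12 | intermediate
9 | triethyl{[1,5-dimethyl-8-(propan-2-yl)tricyclo[4.4.0.0(2,5)]decan-7-yl]oxy}silane, both C6 epimers | C[C@]12CC[C@@H](C(C)C)C(O[Si](CC)(CC)CC)[C@H]1[C@]1(C)CC[C@@H]12 | intermediate
10 | 1,5-dimethyl-8-(propan-2-yl)tricyclo[4.4.0.0(2,5)]decan-7-ol, both carbinol epimers | C[C@]12CC[C@@H](C(C)C)C(O)[C@H]1[C@]1(C)CC[C@@H]12 | intermediate
11 | 1,5-dimethyl-8-(propan-2-yl)tricyclo[4.4.0.0(2,5)]decan-7-one, cis-anti-cis | C[C@]12CC[C@@H](C(C)C)C(=O)[C@H]1[C@]1(C)CC[C@@H]12 | intermediate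
12 | (1(10)E,4Z,7S)-germacra-1(10),4-dien-6-one | C1C/C=C(\C)CC[C@@H](C(C)C)C(=O)/C=C1/C | intermediate
13 | (1(10)E,7S)-4-(phenylselanyl)germacr-1(10)-en-6-one, both C4 epimers | C1C/C=C(\C)CC[C@@H](C(C)C)C(=O)CC1(C)[Se]c1ccccc1 | intermediate
14 | (1(10)E,7S)-4-(phenylseleninyl)germacr-1(10)-en-6-one, stereoisomers at C4 and Se | C1C/C=C(\C)CC[C@@H](C(C)C)C(=O)CC1(C)[Se](=O)c1ccccc1 | intermediate
15 | (1(10)E,4E,7S)-germacra-1(10),4-dien-6-one | C1C/C=C(\C)CC[C@@H](C(C)C)C(=O)/C=C1\C | intermediate
16 | (1(10)E,7S)-6-(trimethylsilyloxy)germacra-1(10),3,5-triene, geometry of the two new ring double bonds not assigned | C[Si](C)(C)OC1=CC(C)=CC/C=C(\C)CC[C@H]1C(C)C | intermediate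
17 | (1(10)E,3S,4E,7S)-3-hydroxygermacra-1(10),4-dien-6-one | O[C@H]1C/C=C(\C)CC[C@@H](C(C)C)C(=O)/C=C1\C | intermediate
18 | (1(10)E,3S,4R,5S,7S)-4,5-epoxy-3-hydroxygermacr-1(10)-en-6-one | O[C@H]1C/C=C(\C)CC[C@@H](C(C)C)C(=O)[C@H]2O[C@]12C | intermediate
19 | angelic acid, (Z)-2-methylbut-2-enoic acid | C/C=C(/C)C(=O)O | starting material
20 | (Z)-2-methylbut-2-enoic 2,4,6-trichlorobenzoic anhydride | C/C=C(/C)C(=O)OC(=O)c1c(Cl)cc(Cl)cc1Cl | intermediate
21 | (1(10)E,3S,4R,5S,7S)-4,5-epoxy-6-oxogermacr-1(10)-en-3-yl (Z)-2-methylbut-2-enoate | C/C=C(/C)C(=O)O[C@H]1C/C=C(\C)CC[C@@H](C(C)C)C(=O)[C@H]2O[C@]12C | intermediate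
22 | (1(10)E,3S,4R,5R,6R,7S)-4,5-epoxy-6-hydroxygermacr-1(10)-en-3-yl (Z)-2-methylbut-2-enoate | C/C=C(/C)C(=O)O[C@H]1C/C=C(\C)CC[C@@H](C(C)C)[C@@H](O)[C@H]2O[C@]12C | intermediate
23 | (1(10)E,3S,4R,5R,6R,7S)-6-acetoxy-4,5-epoxygermacr-1(10)-en-3-yl (Z)-2-methylbut-2-enoate | C/C=C(/C)C(=O)O[C@H]1C/C=C(\C)CC[C@@H](C(C)C)[C@@H](OC(C)=O)[C@H]2O[C@]12C | target

## Step count and least certain steps

Total step count: 14. Longest linear sequence: 14 steps (1 to 23); 4 enters at step 3 and 19 at step 12.

**Step 3 (key step).** The cross-addition may be outrun by oligomerisation of the strained ester 3, and part of the material may leak into head-to-tail or trans-fused cycloaddition, because the intermolecular reaction has only the diradical stability to steer it. The fallback makes the reaction intramolecular. It sets out from 4 and 2. Reduction of 4 with NaBH4 and CeCl3·7H2O gives (6S)-3-methyl-6-(propan-2-yl)cyclohex-2-en-1-ol F1. Esterification of F1 with acid 2 (carbodiimide, DMAP) gives the cyclohexenyl cyclobutenecarboxylate F2. Triplet-sensitised irradiation (thioxanthone, 405 nm) closes C5–C4 and C10–C1 within the ester tether to give the tetracyclic lactone F3, in which the tether enforces the head-to-head, cis-anti-cis arrangement. LiAlH4 opens F3 to diol 6, where the route is rejoined.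

**Step 8.** The product may be consumed by onward Cope rearrangement, or the diyl may fragment the other way to the divinylcyclohexane, because the methyl ketone 11 needs a temperature close to that at which these processes start; the ring-cis bond could also fall at C1=C10. The fallback opens the ring earlier, on the more activated keto ester, where both diyl centres are stabilised and a lower temperature suffices; it also bypasses the deoxygenation on the tricycle. It sets out from 5. Thermolysis at about 160 °C gives methyl (1(10)E,4E,7S)-6-oxogermacra-1(10),4-dien-15-oate F4 (ring-cis at C4=C5). iBu2AlH reduces F4 to the diol (1(10)E,4E,7S)-germacra-1(10),4-diene-6,15-diol F5, in which the C6 oxygen and C15 are held trans across the ring-cis olefin and cannot close a cyclic ether. Selective sulfation of the primary allylic hydroxyl (SO3·pyridine) followed in the same flask by LiAlH4 gives (1(10)E,4Z,7S)-germacra-1(10),4-dien-6-ol F6, and MnO2 oxidises F6 to 12.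

**Step 9.** The selenoxide may eliminate back to the ring-cis enone or toward C3 or C15, since the preference for the ring-trans syn-elimination is argued by analogy only; the conjugate addition to the β,β-disubstituted enone may also be slow. The fallback changes the mechanism to a palladium β-hydride elimination. It sets out from 12. Copper hydride conjugate reduction ([CuH(PPh3)]6 catalyst, PhMe2SiH) gives the regiodefined silyl enol ether (1(10)E,7S)-6-[dimethyl(phenyl)silyloxy]germacra-1(10),5-diene F7 without touching C7, and Saegusa–Ito oxidation of F7 with Pd(OAc)2 in MeCN at 20 °C returns enone 15.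

**Step 10.** Oxygen may be delivered to the wrong face at C3, because the facial bias rests on a conformational preference of a flexible triene that may be small; proton loss from C15 in place of C3 and erosion of the 4E geometry are the other weaknesses. The fallback corrects C3 by inversion in place of facial control. It sets out from 15: should the oxidation deliver mainly the C3 epimer, (1(10)E,3R,4E,7S)-3-hydroxygermacra-1(10),4-dien-6-one F8, Mitsunobu esterification of F8 with 19 (PPh3, diisopropyl azodicarboxylate) gives (1(10)E,3S,4E,7S)-6-oxogermacra-1(10),4-dien-3-yl (Z)-2-methylbut-2-enoate F9 with inversion, and epoxidation of F9 under the conditions of step 11 rejoins the route at 21.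

**Step 11.** The peroxide may add to the inner-face conformer as well, giving the epimeric epoxide, because the outer-face preference and the hydroxyl assistance are both modest in a conformationally mobile enone; prolonged exposure could also start enolisation at C7. The fallback replaces substrate control by catalyst control: epoxidation of 17 with tBuOOH under a La(OiPr)3–BINOL–Ph3As=O catalyst, with the ligand enantiomer matched to the (4R,5S) epoxide, which again gives 18. No new compound is involved.

## Further compounds

F1 | step 3 | (6S)-3-methyl-6-(propan-2-yl)cyclohex-2-en-1-ol, both carbinol epimers | CC1=CC(O)[C@H](C(C)C)CC1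
F2 | step 3 | (6S)-3-methyl-6-(propan-2-yl)cyclohex-2-en-1-yl cyclobut-1-ene-1-carboxylate | CC1=CC(OC(=O)C2=CCC2)[C@H](C(C)C)CC1
F3 | step 3 | tetracyclic lactone joining the C6 oxygen to C15 on the cis-anti-cis tricycle, isopropyl centre as in 4 | CC12CC[C@@H](C(C)C)C3OC(=O)C4(CCC41)C32
F4 | step 8 | methyl (1(10)E,4E,7S)-6-oxogermacra-1(10),4-dien-15-oate, ring-cis at C4=C5 | C1C/C=C(\C)CC[C@@H](C(C)C)C(=O)/C=C1/C(=O)OC
F5 | step 8 | (1(10)E,4E,7S)-germacra-1(10),4-diene-6,15-diol, both C6 epimers | C1C/C=C(\C)CC[C@@H](C(C)C)C(O)/C=C1/CO
F6 | step 8 | (1(10)E,4Z,7S)-germacra-1(10),4-dien-6-ol, both C6 epimers | C1C/C=C(\C)CC[C@@H](C(C)C)C(O)/C=C1/C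
F7 | step 9 | (1(10)E,7S)-6-[dimethyl(phenyl)silyloxy]germacra-1(10),5-diene, both C4 epimers | C1C/C=C(\C)CC[C@@H](C(C)C)C(O[Si](C)(C)c2ccccc2)=CC1C
F8 | step 10 | (1(10)E,3R,4E,7S)-3-hydroxygermacra-1(10),4-dien-6-one | O[C@@H]1C/C=C(\C)CC[C@@H](C(C)C)C(=O)/C=C1\C
F9 | step 10 | (1(10)E,3S,4E,7S)-6-oxogermacra-1(10),4-dien-3-yl (Z)-2-methylbut-2-enoate | C/C=C(/C)C(=O)O[C@H]1C/C=C(\C)CC[C@@H](C(C)C)C(=O)/C=C1\C
F0 | step 11 | none | none
A1 | alternative 1 | 7-isopropenylcyclodeca-1(10),4-diene-8-carboxylic acid with C3 tert-butyldimethylsilyl ether and C6 4-methoxybenzyl ether | OC(=O)[C@H]1C/C(C)=C/C[C@H](O[Si](C)(C)C(C)(C)C)/C(C)=C/[C@H](OCc2ccc(OC)cc2)[C@@H]1C(C)=C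
A2 | alternative 2 | (1(10)E,4Z)-3-(tert-butyldimethylsilyloxy)germacra-1(10),4-dien-6-one | C1/C=C(\C)CC[C@@H](C(C)C)C(=O)/C=C(C)\[C@H]1O[Si](C)(C)C(C)(C)C
A3 | alternative 3 | 6-acetoxy-3-(tert-butyldimethylsilyloxy)germacra-1(10),4-diene | CC(C)(C)[Si](C)(C)O[C@H]1C/C=C(\C)CC[C@@H](C(C)C)[C@@H](OC(C)=O)/C=C1\C
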